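The tetrahydrofuran ring carries an all-trans triad, C2 (guaiacyl), C3 (methyl) and C4 (syringylmethyl), beside an unsubstituted C5H2–O1. Carrying C5 as a lactone carbonyl makes C4 an enolate carbon and C3 the β-carbon of a butenolide. The route rests on one three-component union: lithium dimethylcuprate adds to an (R)-5-aryl butenolide anti to the aryl group, and the enolate so formed is benzylated in the same flask by the syringyl benzylic bromide, anti to the new methyl group. This forms the exocyclic C4–CH2 bond between the halves and sets C3 and C4 from C2, itself set by catalytic asymmetric alkynylation. Lactone-to-ether reduction and debenzylation finish the synthesis.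

Key step: step 5

Assumption: the ProPhenol enantiomer is the one that delivers the alkynyl group to the Re face of the aldehyde, which gives the (S)-carbinol; the sense would be confirmed on the first batch by MTPA ester analysis.

Step 1
Reactants: 1 4-(benzyloxy)-3-methoxybenzaldehyde; 2 methyl propiolate
Product: 3 methyl (S)-4-(4-(benzyloxy)-3-methoxyphenyl)-4-hydroxybut-2-ynoate
Conditions: Me2Zn (3 equiv), ProPhenol ligand (10 mol %, enantiomer for Re-face addition), Ph3P=O (20 mol %), toluene, 4 °C; aq. NH4Cl
Reagents that add atoms: none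
Why: Catalytic enantioselective alkynylation of an aldehyde, in which the dinuclear zinc–ProPhenol complex holds both the aldehyde and the zinc alkynylide formed from 2 and Me2Zn and delivers the alkynyl group to the Re face, so that the ligand alone sets the carbinol center that becomes C2 of the target.

Step 2
Reactants: 3 methyl (S)-4-(4-(benzyloxy)-3-methoxyphenyl)-4-hydroxybut-2-ynoate
Product: 5 (R)-5-(4-(benzyloxy)-3-methoxyphenyl)furan-2(5H)-one, via Z-hydroxy enoate 4 (not isolated)
Conditions: H2 (1 atm), Pd/CaCO3 poisoned with Pb(OAc)2 (Lindlar catalyst), quinoline, EtOAc, rt; then PPTS (cat.), CH2Cl2, rt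
Reagents that add atoms: none
Why: Lindlar semihydrogenation is a syn addition that gives the Z-enoate, whose hydroxyl and ester groups are then close enough to lactonise with loss of methanol, while the carbinol center is not touched (its descriptor changes from S to R only through the priority rules).

Step 3
Reactants: 6 4-(benzyloxy)-3,5-dimethoxybenzaldehyde
Product: 7 (4-(benzyloxy)-3,5-dimethoxyphenyl)methanol
Conditions: NaBH4, MeOH, 0 °C
Reagents that add atoms: none
Why: Borohydride reduction of an aromatic aldehyde to the benzylic alcohol is reliable and leaves the aryl ethers untouched.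

Step 4
Reactants: 7 (4-(benzyloxy)-3,5-dimethoxyphenyl)methanol
Product: 8 2-(benzyloxy)-5-(bromomethyl)-1,3-dimethoxybenzene
Conditions: PBr3 (0.4 equiv), Et2O, 0 °C
Reagents that add atoms: phosphorus tribromide, BrP(Br)Br
Why: Conversion of an electron-rich benzylic alcohol into the bromide through its phosphite ester is fast at 0 °C, and the product is used soon after filtration through silica.

Step 5
Reactants: 5 (R)-5-(4-(benzyloxy)-3-methoxyphenyl)furan-2(5H)-one; 8 2-(benzyloxy)-5-(bromomethyl)-1,3-dimethoxybenzene
Product: 10 (3R,4R,5R)-3-(4-(benzyloxy)-3,5-dimethoxybenzyl)-5-(4-(benzyloxy)-3-methoxyphenyl)-4-methyldihydrofuran-2(3H)-one, via lithium enolate 9 (not isolated)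
Conditions: MeLi (2.2 equiv), CuI (1.1 equiv), Et2O, 0 °C; 5, THF, −78 °C; then 8 (2 equiv), HMPA (or DMPU), −78 → −20 °C; aq. NH4Cl
Reagents that add atoms: lithium dimethylcuprate, [Li+].C[Cu-]C (made in the flask from methyllithium, [Li]C, and CuI)
Why: The cuprate adds to the β-carbon of the butenolide (π-complex, then a β-cuprio enolate of trivalent copper, then reductive elimination) to give lithium enolate 9, which HMPA frees from its aggregates for SN2 C-alkylation by the benzylic bromide 8, forming the bond between the ring α-carbon (C4 of the target) and the syringyl CH2. The closest known reaction type is the three-component conjugate addition–enolate trapping (vicinal difunctionalisation) of cyclic enones and butenolides. No ring is closed: the butenolide ring of 5 is kept and later becomes the tetrahydrofuran ring. The methyl-bearing center (C3 of the target) is controlled by the aryl group on the neighbouring carbinol carbon, which shields one face of the flat butenolide so that methyl enters anti, and the benzyl-bearing center (C4) is controlled in turn by that new methyl group, which sends the electrophile to the opposite face of the enolate. The step needs conjugate addition to outrun removal of the acidic benzylic γ-hydrogen of 5, and C-monoalkylation to outrun O-alkylation and proton exchange; the weakly basic cuprate at −78 °C, the soft and reactive benzylic bromide used in excess and the low temperature should secure this. The anti,anti product is also the most stable all-trans arrangement, so any equilibration at the α-carbon works in the same direction.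

Step 6
Reactants: 10 (3R,4R,5R)-3-(4-(benzyloxy)-3,5-dimethoxybenzyl)-5-(4-(benzyloxy)-3-methoxyphenyl)-4-methyldihydrofuran-2(3H)-one
Product: 11 (3R,4R,5R)-3-(4-(benzyloxy)-3,5-dimethoxybenzyl)-5-(4-(benzyloxy)-3-methoxyphenyl)-4-methyltetrahydrofuran-2-ol (mixture of anomers)
Conditions: i-Bu2AlH (1.1 equiv), CH2Cl2, −78 °C; Rochelle salt work-up
Reagents that add atoms: none
Why: At −78 °C one hydride adds to the lactone carbonyl and the tetrahedral aluminium alkoxide persists until work-up, so the partial reduction should stop at the lactol without touching the three ring stereocenters.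

Step 7
Reactants: 11 (3R,4R,5R)-3-(4-(benzyloxy)-3,5-dimethoxybenzyl)-5-(4-(benzyloxy)-3-methoxyphenyl)-4-methyltetrahydrofuran-2-ol
Product: 12 (2R,3R,4R)-2-(4-(benzyloxy)-3-methoxyphenyl)-4-(4-(benzyloxy)-3,5-dimethoxybenzyl)-3-methyltetrahydrofuran
Conditions: Et3SiH (3 equiv), BF3·OEt2 (1.5 equiv), CH2Cl2, −78 → −40 °C
Reagents that add atoms: none
Why: Ionic hydrogenation, in which BF3·OEt2 ionises the anomeric hydroxyl to a cyclic oxocarbenium ion that Et3SiH reduces to the ring CH2; no stereocenter is formed, and at low temperature the hemiacetal should ionise far faster than the benzylic ether at C2.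

Step 8
Reactants: 12 (2R,3R,4R)-2-(4-(benzyloxy)-3-methoxyphenyl)-4-(4-(benzyloxy)-3,5-dimethoxybenzyl)-3-methyltetrahydrofuran
Product: 13 (2R,3R,4R)-2-(4-hydroxy-3-methoxyphenyl)-4-(4-hydroxy-3,5-dimethoxybenzyl)-3-methyltetrahydrofuran
Conditions: H2 (1 atm), Pd/C (10 %), EtOAc, rt, stopped after uptake of two equivalents
Reagents that add atoms: none
Why: Hydrogenolysis of the two aryl benzyl ethers over Pd/C in a neutral ester solvent should be much faster than cleavage of the dialkyl benzylic C2–O bond of the ring, so both phenols are freed with the tetrahydrofuran intact.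

Compound list
1 | 4-(benzyloxy)-3-methoxybenzaldehyde | COc1cc(C=O)ccc1OCc1ccccc1 | starting material
2 | methyl propiolate | C#CC(=O)OC | starting material
3 | methyl (S)-4-(4-(benzyloxy)-3-methoxyphenyl)-4-hydroxybut-2-ynoate | COc1cc([C@@H](C#CC(=O)OC)O)ccc1OCc1ccccc1 | intermediate
4 | methyl (R,Z)-4-(4-(benzyloxy)-3-methoxyphenyl)-4-hydroxybut-2-enoate (not isolated) | COc1cc([C@@H](/C=C\C(=O)OC)O)ccc1OCc1ccccc1 | intermediate
5 | (R)-5-(4-(benzyloxy)-3-methoxyphenyl)furan-2(5H)-one | COc1cc([C@@H]2OC(=O)C=C2)ccc1OCc1ccccc1 | intermediate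
6 | 4-(benzyloxy)-3,5-dimethoxybenzaldehyde | COc1cc(C=O)cc(OC)c1OCc1ccccc1 | starting material
7 | (4-(benzyloxy)-3,5-dimethoxyphenyl)methanol | COc1cc(CO)cc(OC)c1OCc1ccccc1 | intermediate
8 | 2-(benzyloxy)-5-(bromomethyl)-1,3-dimethoxybenzene | COc1cc(CBr)cc(OC)c1OCc1ccccc1 | intermediate
9 | lithium (4R,5R)-5-(4-(benzyloxy)-3-methoxyphenyl)-4-methyl-4,5-dihydrofuran-2-olate (not isolated) | COc1cc([C@@H]2OC([O-])=C[C@H]2C)ccc1OCc1ccccc1.[Li+] | intermediate
10 | (3R,4R,5R)-3-(4-(benzyloxy)-3,5-dimethoxybenzyl)-5-(4-(benzyloxy)-3-methoxyphenyl)-4-methyldihydrofuran-2(3H)-one | COc1cc([C@@H]2OC(=O)[C@H](Cc3cc(OC)c(OCc4ccccc4)c(OC)c3)[C@H]2C)ccc1OCc1ccccc1 | intermediate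
11 | (3R,4R,5R)-3-(4-(benzyloxy)-3,5-dimethoxybenzyl)-5-(4-(benzyloxy)-3-methoxyphenyl)-4-methyltetrahydrofuran-2-ol, mixture of anomers | COc1cc([C@@H]2OC(O)[C@H](Cc3cc(OC)c(OCc4ccccc4)c(OC)c3)[C@H]2C)ccc1OCc1ccccc1 | intermediate
12 | (2R,3R,4R)-2-(4-(benzyloxy)-3-methoxyphenyl)-4-(4-(benzyloxy)-3,5-dimethoxybenzyl)-3-methyltetrahydrofuran | COc1cc([C@@H]2OC[C@H](Cc3cc(OC)c(OCc4ccccc4)c(OC)c3)[C@H]2C)ccc1OCc1ccccc1 | intermediate
13 | (2R,3R,4R)-2-(4-hydroxy-3-methoxyphenyl)-4-(4-hydroxy-3,5-dimethoxybenzyl)-3-methyltetrahydrofuran | COc1cc([C@@H]2OC[C@H](Cc3cc(OC)c(O)c(OC)c3)[C@H]2C)ccc1O | target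

Total step count: 8.
Longest linear sequence: 6 steps (steps 1, 2, 5, 6, 7, 8; the branch through steps 3 and 4 is equally long).

Steps most likely to fail

Step 5 (key step). The cuprate-derived enolate may alkylate too slowly, so that proton exchange between enolate and product gives dialkylated and unalkylated lactone. The cuprate may also remove the γ-hydrogen of 5, and the configuration at that carbon would then be lost through the achiral 2-oxidofuran. The fallback sets out from 5 and comes back at 10, and it separates the two bond formations. Me2CuLi with Me3SiCl in THF at −78 °C (silyl-accelerated conjugate addition, faster than deprotonation) should give (((4R,5R)-5-(4-(benzyloxy)-3-methoxyphenyl)-4-methyl-4,5-dihydrofuran-2-yl)oxy)trimethylsilane F1. Dilute aqueous acid on work-up should hydrolyse it to (4R,5R)-5-(4-(benzyloxy)-3-methoxyphenyl)-4-methyldihydrofuran-2(3H)-one F2. LiN(SiMe3)2 in THF at −78 °C then regenerates enolate 9 free of copper, and bromide 8 should alkylate it anti to the methyl group to give 10.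

Step 1. Turnover may be low or facial selectivity insufficient with the electron-rich aldehyde, and the propiolate may oligomerise. The fallback sets out from 1 and 2 and comes back at 3. Lithium methyl propiolate (2, LiN(SiMe3)2, THF, −78 °C) should add to 1 to give racemic methyl 4-(4-(benzyloxy)-3-methoxyphenyl)-4-hydroxybut-2-ynoate F3. MnO2 in CH2Cl2 should oxidise it to methyl 4-(4-(benzyloxy)-3-methoxyphenyl)-4-oxobut-2-ynoate F4. Reagent-controlled reduction of the ynone with Alpine-Borane (B-isopinocampheyl-9-borabicyclo[3.3.1]nonane, the enantiomer that delivers hydride to the Re face, THF, rt) should then give (S)-3.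

Step 7. BF3·OEt2 may ionise the electron-rich benzylic C2–O bond, which would lead to ring opening and reduction to acyclic material. The fallback sets out from 10 and comes back at 12, and it avoids Lewis acid altogether. LiAlH4 in THF at 0 °C should give (1R,2R,3R)-3-(4-(benzyloxy)-3,5-dimethoxybenzyl)-1-(4-(benzyloxy)-3-methoxyphenyl)-2-methylbutane-1,4-diol F5. TsCl (1.05 equiv) in pyridine/CH2Cl2 at 0 °C should sulfonylate the primary hydroxyl selectively to give (2R,3R,4R)-2-(4-(benzyloxy)-3,5-dimethoxybenzyl)-4-(4-(benzyloxy)-3-methoxyphenyl)-4-hydroxy-3-methylbutyl 4-methylbenzenesulfonate F6. NaH in THF should then close the ring by 5-exo-tet displacement by the benzylic alkoxide, with retention at C2, to give 12.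

Further compounds
F1 | step 5 | (((4R,5R)-5-(4-(benzyloxy)-3-methoxyphenyl)-4-methyl-4,5-dihydrofuran-2-yl)oxy)trimethylsilane | COc1cc([C@@H]2OC(O[Si](C)(C)C)=C[C@H]2C)ccc1OCc1ccccc1
F2 | step 5 | (4R,5R)-5-(4-(benzyloxy)-3-methoxyphenyl)-4-methyldihydrofuran-2(3H)-one | COc1cc([C@@H]2OC(=O)C[C@H]2C)ccc1OCc1ccccc1
F3 | step 1 | methyl 4-(4-(benzyloxy)-3-methoxyphenyl)-4-hydroxybut-2-ynoate, racemic | COc1cc(C(O)C#CC(=O)OC)ccc1OCc1ccccc1
F4 | step 1 | methyl 4-(4-(benzyloxy)-3-methoxyphenyl)-4-oxobut-2-ynoate | COc1cc(C(=O)C#CC(=O)OC)ccc1OCc1ccccc1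
F5 | step 7 | (1R,2R,3R)-3-(4-(benzyloxy)-3,5-dimethoxybenzyl)-1-(4-(benzyloxy)-3-methoxyphenyl)-2-methylbutane-1,4-diol | COc1cc([C@H](O)[C@H](C)[C@H](CO)Cc2cc(OC)c(OCc3ccccc3)c(OC)c2)ccc1OCc1ccccc1
F6 | step 7 | (2R,3R,4R)-2-(4-(benzyloxy)-3,5-dimethoxybenzyl)-4-(4-(benzyloxy)-3-methoxyphenyl)-4-hydroxy-3-methylbutyl 4-methylbenzenesulfonate | COc1cc([C@H](O)[C@H](C)[C@H](COS(=O)(=O)c2ccc(C)cc2)Cc2cc(OC)c(OCc3ccccc3)c(OC)c2)ccc1OCc1ccccc1
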